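**Strategy.** Ring A is closed at C1–C10 by an anionic oxy-Cope rearrangement. The target carries oxygen at C3 and C8, 1,6-related across C1–C10, and rings A and B are cis-fused at C5/C10: this is the retron of a 2-vinylbicyclo[2.2.2]oct-5-en-2-ol. In one operation the [3,3] shift forms C1–C10, breaks C3–C8, sets H-10 cis to the C5 methyl, and releases the C3 ketone and a regiodefined C8 enol ether, the handle for C9 oxygenation. The precursor is a bicyclooctenol built from (S)-carvone: the carvone ring supplies C3–C8 (its methyl becomes the C4 methyl, its isopropenyl-bearing carbon C7), and its C3–C8 bond is the one that is sacrificed.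

Key step: step 8

Remark: eremophilane numbering is used for the decalin stages (ring carbons C1–C10, methyls on C4 and C5, isopropenyl on C7, ketone C8), β is the face of the C5 methyl, and "7-epi" means isopropenyl α; C7 and C9, both α to the C8 ketone, are assumed to be under thermodynamic control once the 3α-oxygen and 4β-methyl are in place, so the carvone-derived C7 centre is inverted in the last step.

Step 1
Reactants: 1 (S)-(+)-carvone
Product: 2 (5S)-1,2-dimethyl-5-(prop-1-en-2-yl)cyclohex-2-en-1-ol (C1 epimer mixture)
Conditions: MeLi, Et2O, −78 °C → 0 °C; H2O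
Reagents that add atoms: methyllithium [Li]C
Why: 1,2-addition of an organolithium to the enone carbonyl brings in the carbon that becomes the C5 methyl group, and the new carbinol centre is erased in step 2, so its configuration is irrelevant.

Step 2
Reactants: 2 (5S)-1,2-dimethyl-5-(prop-1-en-2-yl)cyclohex-2-en-1-ol
Product: 3 (5R)-2,3-dimethyl-5-(prop-1-en-2-yl)cyclohex-2-en-1-one
Conditions: PCC, 4 Å MS, CH2Cl2, rt
Reagents that add atoms: pyridinium chlorochromate [O-][Cr](=O)(=O)Cl.c1cc[nH+]cc1
Why: Babler–Dauben oxidative 1,3-transposition (chromate ester, [3,3] shift, oxidation) of the tertiary allylic alcohol should give the β-methyl enone; no stereocentre is formed and the isopropenyl centre is untouched (its descriptor changes only through CIP priorities).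

Step 3
Reactants: 3 (5R)-2,3-dimethyl-5-(prop-1-en-2-yl)cyclohex-2-en-1-one
Product: 4 (5S,6S)-6-hydroxy-2,3-dimethyl-5-(prop-1-en-2-yl)cyclohex-2-en-1-one (OH trans to isopropenyl)
Conditions: LDA, THF, −78 °C; 2-(phenylsulfonyl)-3-phenyloxaziridine, −78 °C; H2O
Reagents that add atoms: 2-(phenylsulfonyl)-3-phenyloxaziridine O=S(=O)(N1OC1c1ccccc1)c1ccccc1
Why: kinetic α'-deprotonation of the enone followed by sulfonyloxaziridine enolate hydroxylation should place the oxygen that becomes the bridgehead oxygen, anti to the neighbouring isopropenyl group; this centre becomes sp2 again in step 5.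

Step 4
Reactants: 4 (5S,6S)-6-hydroxy-2,3-dimethyl-5-(prop-1-en-2-yl)cyclohex-2-en-1-one
Product: 5 (5S,6S)-6-methoxy-2,3-dimethyl-5-(prop-1-en-2-yl)cyclohex-2-en-1-one
Conditions: MeI, Ag2O, MeCN, 40 °C
Reagents that add atoms: iodomethane CI
Why: silver-oxide-mediated O-methylation (Purdie methylation) caps the α-ketol under nearly neutral conditions as a methyl ether that cannot migrate in the alkoxide chemistry of step 8; no stereocentre changes.

Step 5
Reactants: 5 (5S,6S)-6-methoxy-2,3-dimethyl-5-(prop-1-en-2-yl)cyclohex-2-en-1-one, 6 phenyl vinyl sulfoxide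
Product: 7 1-methoxy-3,4-dimethyl-5-(phenylsulfinyl)-7-(prop-1-en-2-yl)bicyclo[2.2.2]octan-2-one (new bridge anti to isopropenyl; mixture at C3/C5/S)
Conditions: LDA, THF, −78 °C; 6, −78 → 0 °C; H2O
Reagents that add atoms: phenyl vinyl sulfoxide C=CS(=O)c1ccccc1
Why: double Michael (Michael–Michael) annulation of the cross-conjugated dienolate, in which the methoxy-bearing α'-carbon adds to the vinyl sulfoxide and the α-sulfinyl carbanion closes onto the β-carbon of the enone, both anti to the isopropenyl group, which sets the two bridgeheads (future C8 and the quaternary C5).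

Step 6
Reactants: 7 1-methoxy-3,4-dimethyl-5-(phenylsulfinyl)-7-(prop-1-en-2-yl)bicyclo[2.2.2]octan-2-one
Product: 8 1-methoxy-3,4-dimethyl-7-(prop-1-en-2-yl)bicyclo[2.2.2]oct-5-en-2-one (3-methyl syn to C5=C6; 7-isopropenyl syn to the C2–C3 bridge)
Conditions: NaHCO3, PhMe, 110 °C; then DBU (0.2 equiv), rt
Reagents that add atoms: none
Why: thermal syn-elimination of the sulfoxide (sulfoxide pyrolysis) toward the only β-hydrogens should give the etheno bridge, and DBU equilibrates the α-methyl to the face of that double bond, away from the bridge carrying the isopropenyl group (thermodynamic control of the future C4).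

Step 7
Reactants: 8 1-methoxy-3,4-dimethyl-7-(prop-1-en-2-yl)bicyclo[2.2.2]oct-5-en-2-one, 9 vinylmagnesium bromide
Product: 10 1-methoxy-3,4-dimethyl-7-(prop-1-en-2-yl)-2-vinylbicyclo[2.2.2]oct-5-en-2-ol (vinyl syn to C5=C6; OH syn to the C7–C8 bridge)
Conditions: CeCl3, THF, −78 → 0 °C; H2O
Reagents that add atoms: vinylmagnesium bromide C=C[Mg]Br
Why: organocerium 1,2-addition to the hindered, enolisable ketone should occur from the etheno-bridge face, because the isopropenyl group on C7 lies across the other face of the carbonyl, which sets the carbinol centre with vinyl syn to the double bond as the rearrangement requires.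

Step 8
Reactants: 10 1-methoxy-3,4-dimethyl-7-(prop-1-en-2-yl)-2-vinylbicyclo[2.2.2]oct-5-en-2-ol
Product: 13 8-methoxy-7-epi-eremophila-8(9),11-dien-3-one (cis-fused; 4β-Me; 5β-Me; 10β-H; 7α-isopropenyl), via potassium alkoxide 11 (not isolated), via potassium enolate 12 (not isolated)
Conditions: KH, 18-crown-6, THF, 0 °C → rt; AcOH, −78 °C
Reagents that add atoms: none
Why: KH deprotonates 10 to potassium alkoxide 11, whose C3–C8 σ bond (eremophilane numbering) is weakened by the alkoxide and by the bridgehead methoxy group, and a concerted alkoxide-accelerated [3,3] sigmatropic shift through the boat transition state imposed by the bicycle joins the vinyl terminus C1 to C10 while C3–C8 breaks, giving enolate 12, which the cold AcOH quench protonates to 13 before the C4 methyl can epimerise. The closest known reaction type is the anionic oxy-Cope rearrangement of 1-alkoxy-2-vinylbicyclo[2.2.2]oct-5-en-2-ols to cis-fused octalones. Ring A is the only ring closed, in a sigmatropic mode in which both allyl halves react suprafacially and no separate nucleophile–electrophile pair is involved; ring B already exists as the cyclohexene half of the cage and is merely set free. The one new stereocentre, C10, is controlled by the cage: C1 can reach C10 only from the side of the C3–C4 bridge, so H-10 ends cis to the C5 methyl group (cis-decalin), while C4, C5 and C7 are carried over unchanged. The step needs [3,3] shift rather than [1,3] shift or fragmentation, which is secured by the syn relation of the vinyl group and the etheno bridge set in step 7, and the positions of the new enolate (C2=C3) and enol ether (C8=C9) double bonds follow from the mechanism.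

Step 9
Reactants: 13 8-methoxy-7-epi-eremophila-8(9),11-dien-3-one
Product: 14 8-methoxy-7-epi-eremophila-8(9),11-dien-3α-ol
Conditions: L-selectride, THF, −78 °C; H2O
Reagents that add atoms: none
Why: hindered trialkylborohydride reduction under steric approach control: with the isopropenyl group still α, the cis-decalin should prefer the chair–chair form in which that group is pseudo-equatorial and C6 is axial on ring A, so ring B screens the α face of the C3 carbonyl and hydride should arrive from the β face along the equatorial trajectory, setting C3 as the 3α-alcohol (trans to the C4 methyl).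

Step 10
Reactants: 14 8-methoxy-7-epi-eremophila-8(9),11-dien-3α-ol
Product: 16 3α,9β-dihydroxy-7-epi-eremophil-11-en-8-one, via methoxy epoxide 15 (not isolated)
Conditions: DMDO (1.05 equiv), acetone/CH2Cl2, −78 °C; then AcOH, THF/H2O, 0 °C
Reagents that add atoms: dimethyldioxirane CC1(C)OO1; water O
Why: Rubottom-type oxidation: the enol ether is by far the most electron-rich alkene, so epoxidation should occur there and not at the isopropenyl group, and hydrolysis of the alkoxy epoxide gives the C8 ketone with oxygen only at C9; attack is expected mainly on the β face, and C9 stays epimerisable, so either epimer converges in step 12.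

Step 11
Reactants: 16 3α,9β-dihydroxy-7-epi-eremophil-11-en-8-one, 17 3-methylbut-2-enoyl chloride
Product: 18 7-epi-19 (3α,9β-bis(3-methylbut-2-enoyloxy)-7α-isopropenyl ketone)
Conditions: 17 (3 equiv), pyridine, DMAP (cat.), CH2Cl2, 0 °C → rt
Reagents that add atoms: 3-methylbut-2-enoyl chloride CC(C)=CC(Cl)=O
Why: DMAP-catalysed acylation of both secondary hydroxyls with the acid chloride installs the two senecioates without touching any stereocentre.

Step 12
Reactants: 18 7-epi-19
Product: 19 CNP0264508.1, (3R,4R,5R,7R,9R,10S)-8-oxoeremophil-11-ene-3,9-diyl bis(3-methylbut-2-enoate)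
Conditions: DBU (0.3 equiv), PhMe, rt
Reagents that add atoms: none
Why: base-mediated epimerisation through the C8 enolate under thermodynamic control: with the 3α-ester and 4β-methyl fixed, only the 7β,9β-isomer can place all four ring substituents equatorial in one cis-decalin chair–chair form, so C7 (and C9 if needed) should equilibrate to the target configuration.

**Compound list**

1 | (S)-(+)-carvone | CC1=CC[C@@H](CC1=O)C(C)=C | starting material
2 | (5S)-1,2-dimethyl-5-(prop-1-en-2-yl)cyclohex-2-en-1-ol (C1 epimers) | CC1=CC[C@@H](CC1(C)O)C(C)=C | intermediate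
3 | (5R)-2,3-dimethyl-5-(prop-1-en-2-yl)cyclohex-2-en-1-one | CC1=C(C)C(=O)C[C@@H](C1)C(C)=C | intermediate
4 | (5S,6S)-6-hydroxy-2,3-dimethyl-5-(prop-1-en-2-yl)cyclohex-2-en-1-one | O[C@@H]1C(=O)C(C)=C(C)C[C@H]1C(C)=C | intermediate
5 | (5S,6S)-6-methoxy-2,3-dimethyl-5-(prop-1-en-2-yl)cyclohex-2-en-1-one | CO[C@@H]1C(=O)C(C)=C(C)C[C@H]1C(C)=C | intermediate
6 | phenyl vinyl sulfoxide (racemic) | C=CS(=O)c1ccccc1 | starting material
7 | 1-methoxy-3,4-dimethyl-5-(phenylsulfinyl)-7-(prop-1-en-2-yl)bicyclo[2.2.2]octan-2-one (mixture at C3, C5, S) | CO[C@]12CC(S(=O)c3ccccc3)[C@](C)(C[C@H]1C(C)=C)C(C)C2=O | intermediate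
8 | 1-methoxy-3,4-dimethyl-7-(prop-1-en-2-yl)bicyclo[2.2.2]oct-5-en-2-one | CO[C@]12C=C[C@](C)(C[C@H]1C(C)=C)[C@@H](C)C2=O | intermediate
9 | vinylmagnesium bromide | C=C[Mg]Br | starting material
10 | 1-methoxy-3,4-dimethyl-7-(prop-1-en-2-yl)-2-vinylbicyclo[2.2.2]oct-5-en-2-ol | CO[C@]12C=C[C@](C)(C[C@H]1C(C)=C)[C@@H](C)[C@@]2(O)C=C | intermediate
11 | potassium alkoxide of 10 | CO[C@]12C=C[C@](C)(C[C@H]1C(C)=C)[C@@H](C)[C@@]2([O-])C=C.[K+] | intermediate
12 | potassium C2=C3 enolate of 13 | COC1=C[C@H]2CC=C([O-])[C@H](C)[C@@]2(C)C[C@H]1C(C)=C.[K+] | intermediate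
13 | 8-methoxy-7-epi-eremophila-8(9),11-dien-3-one | COC1=C[C@H]2CCC(=O)[C@H](C)[C@@]2(C)C[C@H]1C(C)=C | intermediate
14 | 8-methoxy-7-epi-eremophila-8(9),11-dien-3α-ol | COC1=C[C@H]2CC[C@@H](O)[C@H](C)[C@@]2(C)C[C@H]1C(C)=C | intermediate
15 | 8β,9β-epoxy-8α-methoxy-7-epi-eremophil-11-en-3α-ol | CO[C@]13O[C@@H]3[C@H]2CC[C@@H](O)[C@H](C)[C@@]2(C)C[C@H]1C(C)=C | intermediate
16 | 3α,9β-dihydroxy-7-epi-eremophil-11-en-8-one | C=C(C)[C@@H]1C[C@@]2(C)[C@H](CC[C@@H](O)[C@@H]2C)[C@@H](O)C1=O | intermediate
17 | 3-methylbut-2-enoyl chloride | CC(C)=CC(Cl)=O | starting material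
18 | 7-epi-19 | C=C(C)[C@@H]1C[C@@]2(C)[C@H](CC[C@@H](OC(=O)C=C(C)C)[C@@H]2C)[C@@H](OC(=O)C=C(C)C)C1=O | intermediate
19 | CNP0264508.1 | C=C(C)[C@H]1C[C@@]2(C)[C@H](CC[C@@H](OC(=O)C=C(C)C)[C@@H]2C)[C@@H](OC(=O)C=C(C)C)C1=O | target

**Total step count:** 12. **Longest linear sequence:** 12 steps (1 → 19).

**Steps most likely to fail**

Step 5. The tandem conjugate addition may stall after the first addition, because a fully substituted enolate carbon has to add and the second addition has to build a quaternary bridgehead, or the vinyl sulfoxide may be consumed by proton transfer. The fallback sets out from 5 and comes back at 8. Silylation (TBSOTf, Et3N, CH2Cl2, −78 °C) gives the 2-silyloxy diene, tert-butyldimethylsilyl dienol ether F1. A thermal Diels–Alder reaction with (E)-1,2-bis(phenylsulfonyl)ethylene (PhMe, 80 °C), again anti to the isopropenyl group, gives the bis-sulfone adduct F2. Reductive elimination of both sulfonyl groups (Na/Hg, NaH2PO4, MeOH, −20 °C) gives the bicyclooctadiene silyl enol ether F3. Desilylation (TBAF, AcOH, THF) followed by the DBU equilibration of step 6 should give 8.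

Step 9. The risk is poor facial selectivity: the cis-decalin can also react through its second chair–chair form, in which the α face of the C3 carbonyl is open, so hydride may enter from the α face. The fallback sets out from 13 and comes back at 18. The product of that pathway, 3β-alcohol F4, is then used instead. Mitsunobu esterification with 3-methylbut-2-enoic acid (PPh3, DIAD, PhMe) inverts C3 and installs the first ester, giving the 3α-senecioate enol ether F5. Enol ether oxidation as in step 10 gives the 9β-hydroxy ketone F6, and acylation of the C9 hydroxyl as in step 11 gives 18.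

Step 12. The equilibration may be accompanied by migration of the C9 acyl group to O8 through the enediolate, or by movement of the isopropenyl double bond into conjugation with the ketone. The fallback sets out from 16 and comes back at 19. Silylation of both hydroxyls (TESOTf, 2,6-lutidine, CH2Cl2) gives the bis(triethylsilyl) ether F7. Epimerisation with DBU at this stage, where no acyl group can migrate, gives the 7β-isopropenyl bis(triethylsilyl) ether F8. Desilylation (HF·pyridine, THF) gives the 7β-diol ketone F9, and acylation with 17 as in step 11 gives 19.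

**Further compounds**

F1 | step 5 | tert-butyldimethylsilyl dienol ether of 5 | COC1=C(O[Si](C)(C)C(C)(C)C)C(C)=C(C)C[C@H]1C(C)=C
F2 | step 5 | bis-sulfone Diels–Alder adduct (trans sulfonyl groups) | CO[C@]12C(S(=O)(=O)c3ccccc3)C(S(=O)(=O)c3ccccc3)[C@](C)(C[C@H]1C(C)=C)C(C)=C2O[Si](C)(C)C(C)(C)C
F3 | step 5 | bicyclooctadiene silyl enol ether | CO[C@]12C=C[C@](C)(C[C@H]1C(C)=C)C(C)=C2O[Si](C)(C)C(C)(C)C
F4 | step 9 | 8-methoxy-7-epi-eremophila-8(9),11-dien-3β-ol | COC1=C[C@H]2CC[C@H](O)[C@H](C)[C@@]2(C)C[C@H]1C(C)=C
F5 | step 9 | 3α-senecioate of the enol ether | COC1=C[C@H]2CC[C@@H](OC(=O)C=C(C)C)[C@H](C)[C@@]2(C)C[C@H]1C(C)=C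
F6 | step 9 | 9β-hydroxy-8-oxo-7-epi 3α-senecioate | C=C(C)[C@@H]1C[C@@]2(C)[C@H](CC[C@@H](OC(=O)C=C(C)C)[C@@H]2C)[C@@H](O)C1=O
F7 | step 12 | bis(triethylsilyl) ether of 16 | C=C(C)[C@@H]1C[C@@]2(C)[C@H](CC[C@@H](O[Si](CC)(CC)CC)[C@@H]2C)[C@@H](O[Si](CC)(CC)CC)C1=O
F8 | step 12 | 7β-isopropenyl bis(triethylsilyl) ether | C=C(C)[C@H]1C[C@@]2(C)[C@H](CC[C@@H](O[Si](CC)(CC)CC)[C@@H]2C)[C@@H](O[Si](CC)(CC)CC)C1=O
F9 | step 12 | 3α,9β-dihydroxyeremophil-11-en-8-one (7β) | C=C(C)[C@H]1C[C@@]2(C)[C@H](CC[C@@H](O)[C@@H]2C)[C@@H](O)C1=O
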